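## Retrosynthetic overview

1. The target comes from global MOM removal of a 7-hydroxy-8-(1,1-dimethylallyl)flavone, itself made by aromatic Claisen rearrangement of the 7-O-prenyl ether (C8–C bond).
2. The C2=C3 bond of ring C comes from dehydration of a 3-hydroxy-3-prenylflavanone.
3. Key step: the C3–C4 bond is made by a carbene-catalysed intramolecular crossed benzoin. The ring A formyl carbon reacts as an acyl anion and attacks the side-chain ketone carbon, so two carbonyl carbons are joined.
4. The benzoin substrate is an aryl ether made by Mitsunobu coupling of 2,6-dihydroxy-4-(prenyloxy)benzaldehyde with a ring B acyloin. The acyloin comes from the ring B aldehyde and lithiated 2-prenyl-1,3-dithiane, a second acyl anion equivalent.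
5. Ring order: rings A and B are bought as benzaldehydes; ring C is the only ring formed (step 7).

Assumption: the target has no stereocentre, so there is no enantiomer to select; chiral intermediates are carried as racemates or diastereomer mixtures because all their stereocentres are destroyed in step 8.

## Route

Step 1
Reactants: 1 2,4-dihydroxybenzaldehyde
Product: 2 2,4-bis(methoxymethoxy)benzaldehyde
Conditions: MOMCl (2.5 equiv), K2CO3 (3 equiv), acetone, reflux
Reagents that add atoms: chloromethyl methyl ether (MOMCl), COCCl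
Why: Williamson-type O-alkylation of both phenoxides (excess reagent and heat for the chelated 2-OH) gives acetal ethers that survive the organolithium, Mitsunobu, carbene, strong-base and thermal steps and come off together at the end.

Step 2
Reactants: 3 1,3-dithiane; 4 prenyl bromide (1-bromo-3-methylbut-2-ene); 2 2,4-bis(methoxymethoxy)benzaldehyde
Product: 6 racemic [2,4-bis(methoxymethoxy)phenyl][2-(3-methylbut-2-en-1-yl)-1,3-dithian-2-yl]methanol, via 2-prenyl-1,3-dithiane 5 (not isolated)
Conditions: 3, n-BuLi, THF, −30 °C; 4, −78 → 0 °C; n-BuLi, −30 °C; 2, −78 °C; then H2O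
Reagents that add atoms: none
Why: Corey–Seebach umpolung, in which the lithiated dithiane is alkylated at the primary carbon of prenyl bromide (no allylic transposition, unlike prenyl-metal additions to acyl groups) and, after a second lithiation, the masked 4-methylpent-3-enoyl anion adds to aldehyde 2, giving one stereocentre as a racemate that is erased in step 8.

Step 3
Reactants: 6 racemic [2,4-bis(methoxymethoxy)phenyl][2-(3-methylbut-2-en-1-yl)-1,3-dithian-2-yl]methanol
Product: 7 racemic 1-[2,4-bis(methoxymethoxy)phenyl]-1-hydroxy-5-methylhex-4-en-2-one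
Conditions: MeI (10 equiv), CaCO3 (5 equiv), MeCN–H2O (9:1), 45 °C
Reagents that add atoms: water, O
Why: alkylative dithioacetal hydrolysis (S-methylation, then hydrolysis of the sulfonium) is non-oxidising and buffered, so the electron-rich arene, the MOM acetals and the trisubstituted alkene are untouched and the acyloin is not tautomerised by base.

Step 4
Reactants: 8 2,4,6-trihydroxybenzaldehyde; 4 prenyl bromide (1-bromo-3-methylbut-2-ene)
Product: 9 2,6-dihydroxy-4-[(3-methylbut-2-en-1-yl)oxy]benzaldehyde
Conditions: K2CO3 (1.0 equiv), 4 (1.0 equiv), acetone, 0 °C → rt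
Reagents that add atoms: none
Why: Williamson mono-O-alkylation occurs at the para hydroxyl, the most acidic one and the only one not hydrogen-bonded to the formyl group, and the two hydroxyls left are equivalent by symmetry.

Step 5
Reactants: 9 2,6-dihydroxy-4-[(3-methylbut-2-en-1-yl)oxy]benzaldehyde; 7 racemic 1-[2,4-bis(methoxymethoxy)phenyl]-1-hydroxy-5-methylhex-4-en-2-one
Product: 10 racemic 2-{[1-(2,4-bis(methoxymethoxy)phenyl)-5-methyl-2-oxohex-4-en-1-yl]oxy}-6-hydroxy-4-[(3-methylbut-2-en-1-yl)oxy]benzaldehyde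
Conditions: PPh3, DIAD, THF, 0 °C → rt (9 in 1.5-fold excess)
Reagents that add atoms: none
Why: Mitsunobu etherification, in which the acidic chelated phenol (pKa about 8) displaces the activated carbinol by SN2 (helped by the adjacent carbonyl) in a neutral medium that avoids acyloin tautomerisation and intramolecular aldol; the second phenol stays chelated and unreacted, and the racemic centre is erased in step 8.

Step 6
Reactants: 10 racemic 2-{[1-(2,4-bis(methoxymethoxy)phenyl)-5-methyl-2-oxohex-4-en-1-yl]oxy}-6-hydroxy-4-[(3-methylbut-2-en-1-yl)oxy]benzaldehyde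
Product: 11 racemic 2-{[1-(2,4-bis(methoxymethoxy)phenyl)-5-methyl-2-oxohex-4-en-1-yl]oxy}-6-(methoxymethoxy)-4-[(3-methylbut-2-en-1-yl)oxy]benzaldehyde
Conditions: MOMCl, i-Pr2NEt, CH2Cl2, 0 °C → rt
Reagents that add atoms: chloromethyl methyl ether (MOMCl), COCCl
Why: acetal protection with a hindered amine base does not enolise the ketone, removes the phenol that would become a deactivating phenoxide in step 7, and removes the 5-OH chelate that would open the C6 pathway in step 9.

Step 7
Reactants: 11 racemic 2-{[1-(2,4-bis(methoxymethoxy)phenyl)-5-methyl-2-oxohex-4-en-1-yl]oxy}-6-(methoxymethoxy)-4-[(3-methylbut-2-en-1-yl)oxy]benzaldehyde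
Product: 12 2-[2,4-bis(methoxymethoxy)phenyl]-3-hydroxy-5-(methoxymethoxy)-3-(3-methylbut-2-en-1-yl)-7-[(3-methylbut-2-en-1-yl)oxy]-2,3-dihydro-4H-chromen-4-one (racemic mixture of C2/C3 diastereomers)
Conditions: 3-benzyl-5-(2-hydroxyethyl)-4-methylthiazolium chloride (20 mol %), Et3N (30 mol %), t-BuOH–THF (1:1), 50 °C, under argon
Reagents that add atoms: none
Why: intramolecular crossed aldehyde–ketone benzoin reaction, in which the small thiazol-2-ylidene turns the doubly ortho-substituted formyl carbon into a Breslow intermediate (acyl anion equivalent) that adds 6-exo to the ketone carbonyl and closes ring C through the C3–C4 bond; the two stereocentres form without control and both disappear in step 8.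

Step 8
Reactants: 12 2-[2,4-bis(methoxymethoxy)phenyl]-3-hydroxy-5-(methoxymethoxy)-3-(3-methylbut-2-en-1-yl)-7-[(3-methylbut-2-en-1-yl)oxy]-2,3-dihydro-4H-chromen-4-one
Product: 15 2-[2,4-bis(methoxymethoxy)phenyl]-5-(methoxymethoxy)-3-(3-methylbut-2-en-1-yl)-7-[(3-methylbut-2-en-1-yl)oxy]-4H-chromen-4-one, via tertiary mesylate 13 (not isolated), via exocyclic dienone 14 (not isolated)
Conditions: MsCl, Et3N, CH2Cl2, 0 °C; aqueous wash and solvent swap (crude 13); t-BuOK (1.5 equiv), THF, −20 → 0 °C
Reagents that add atoms: methanesulfonyl chloride (MsCl), CS(=O)(=O)Cl (its atoms are carried by 13 only)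
Why: sulfene mesylation of the tertiary α-ketol and base-induced E2 dehydrosulfonylation (as in α-bromoketone to enone eliminations) give the γ-pyrone when C2–H is lost and dienone 14 when a side-chain hydrogen is lost; t-BuOK then removes the benzylic, allylic C2–H of 14 and the pentadienyl anion is protonated at its central carbon, so all material converges on the aromatic-stabilised chromone 15 with the prenyl alkene in place and no stereocentre left.

Step 9
Reactants: 15 2-[2,4-bis(methoxymethoxy)phenyl]-5-(methoxymethoxy)-3-(3-methylbut-2-en-1-yl)-7-[(3-methylbut-2-en-1-yl)oxy]-4H-chromen-4-one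
Product: 16 2-[2,4-bis(methoxymethoxy)phenyl]-7-hydroxy-5-(methoxymethoxy)-8-(2-methylbut-3-en-2-yl)-3-(3-methylbut-2-en-1-yl)-4H-chromen-4-one
Conditions: N,N-diethylaniline, 190 °C, sealed tube, 2 h
Reagents that add atoms: none
Why: aromatic Claisen [3,3] rearrangement of the aryl prenyl ether and re-aromatisation give the ortho 1,1-dimethylallyl phenol, directed to C8 because the C7–C8 bond has the higher double-bond character in a chromone whose 5-oxygen is not chelated (7-allyloxychromones and coumarins rearrange to C8), while the basic solvent suppresses acid-catalysed cyclisation of the product.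

Step 10
Reactants: 16 2-[2,4-bis(methoxymethoxy)phenyl]-7-hydroxy-5-(methoxymethoxy)-8-(2-methylbut-3-en-2-yl)-3-(3-methylbut-2-en-1-yl)-4H-chromen-4-one
Product: 17 2-(2,4-dihydroxyphenyl)-5,7-dihydroxy-8-(2-methylbut-3-en-2-yl)-3-(3-methylbut-2-en-1-yl)-4H-chromen-4-one (target)
Conditions: HCl (1.25 M in MeOH), 40 °C, monitored and stopped at full conversion
Reagents that add atoms: none
Why: acid-catalysed transacetalisation to methanol removes the three MOM groups (the peri 5-O-MOM fastest), and the mild, water-poor conditions at low temperature leave the prenyl and 1,1-dimethylallyl alkenes unhydrated and uncyclised.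

## Compound list

1 | 2,4-dihydroxybenzaldehyde | O=Cc1ccc(O)cc1O | starting material
2 | 2,4-bis(methoxymethoxy)benzaldehyde | O=Cc1ccc(OCOC)cc1OCOC | intermediate
3 | 1,3-dithiane | C1CSCSC1 | starting material
4 | prenyl bromide (1-bromo-3-methylbut-2-ene) | CC(C)=CCBr | starting material
5 | 2-(3-methylbut-2-en-1-yl)-1,3-dithiane | CC(C)=CCC1SCCCS1 | intermediate (not isolated)
6 | [2,4-bis(methoxymethoxy)phenyl][2-(3-methylbut-2-en-1-yl)-1,3-dithian-2-yl]methanol, racemic | CC(C)=CCC1(SCCCS1)C(O)c1ccc(OCOC)cc1OCOC | intermediate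
7 | 1-[2,4-bis(methoxymethoxy)phenyl]-1-hydroxy-5-methylhex-4-en-2-one, racemic | CC(C)=CCC(=O)C(O)c1ccc(OCOC)cc1OCOC | intermediate
8 | 2,4,6-trihydroxybenzaldehyde | O=Cc1c(O)cc(O)cc1O | starting material
9 | 2,6-dihydroxy-4-[(3-methylbut-2-en-1-yl)oxy]benzaldehyde | O=Cc1c(O)cc(OCC=C(C)C)cc1O | intermediate
10 | 2-{[1-(2,4-bis(methoxymethoxy)phenyl)-5-methyl-2-oxohex-4-en-1-yl]oxy}-6-hydroxy-4-[(3-methylbut-2-en-1-yl)oxy]benzaldehyde, racemic | O=Cc1c(O)cc(OCC=C(C)C)cc1OC(C(=O)CC=C(C)C)c1ccc(OCOC)cc1OCOC | intermediate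
11 | 2-{[1-(2,4-bis(methoxymethoxy)phenyl)-5-methyl-2-oxohex-4-en-1-yl]oxy}-6-(methoxymethoxy)-4-[(3-methylbut-2-en-1-yl)oxy]benzaldehyde, racemic | O=Cc1c(OCOC)cc(OCC=C(C)C)cc1OC(C(=O)CC=C(C)C)c1ccc(OCOC)cc1OCOC | intermediate
12 | 2-[2,4-bis(methoxymethoxy)phenyl]-3-hydroxy-5-(methoxymethoxy)-3-(3-methylbut-2-en-1-yl)-7-[(3-methylbut-2-en-1-yl)oxy]-2,3-dihydro-4H-chromen-4-one, racemic, both C2/C3 diastereomers (configuration not defined) | O=C1c2c(OCOC)cc(OCC=C(C)C)cc2OC(c2ccc(OCOC)cc2OCOC)C1(O)CC=C(C)C | intermediate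
13 | 2-[2,4-bis(methoxymethoxy)phenyl]-5-(methoxymethoxy)-3-(3-methylbut-2-en-1-yl)-7-[(3-methylbut-2-en-1-yl)oxy]-4-oxo-3,4-dihydro-2H-chromen-3-yl methanesulfonate, racemic diastereomer mixture | O=C1c2c(OCOC)cc(OCC=C(C)C)cc2OC(c2ccc(OCOC)cc2OCOC)C1(OS(C)(=O)=O)CC=C(C)C | intermediate (not isolated)
14 | 2-[2,4-bis(methoxymethoxy)phenyl]-5-(methoxymethoxy)-3-(3-methylbut-2-en-1-ylidene)-7-[(3-methylbut-2-en-1-yl)oxy]-2,3-dihydro-4H-chromen-4-one, racemic, E/Z not defined | O=C1c2c(OCOC)cc(OCC=C(C)C)cc2OC(c2ccc(OCOC)cc2OCOC)C1=CC=C(C)C | intermediate (not isolated)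
15 | 2-[2,4-bis(methoxymethoxy)phenyl]-5-(methoxymethoxy)-3-(3-methylbut-2-en-1-yl)-7-[(3-methylbut-2-en-1-yl)oxy]-4H-chromen-4-one | O=c1c(CC=C(C)C)c(-c2ccc(OCOC)cc2OCOC)oc2cc(OCC=C(C)C)cc(OCOC)c12 | intermediate
16 | 2-[2,4-bis(methoxymethoxy)phenyl]-7-hydroxy-5-(methoxymethoxy)-8-(2-methylbut-3-en-2-yl)-3-(3-methylbut-2-en-1-yl)-4H-chromen-4-one | O=c1c(CC=C(C)C)c(-c2ccc(OCOC)cc2OCOC)oc2c(C(C)(C)C=C)c(O)cc(OCOC)c12 | intermediate
17 | 2-(2,4-dihydroxyphenyl)-5,7-dihydroxy-8-(2-methylbut-3-en-2-yl)-3-(3-methylbut-2-en-1-yl)-4H-chromen-4-one (achiral) | C=CC(C)(C)c1c(O)cc(O)c2c(=O)c(CC=C(C)C)c(-c3ccc(O)cc3O)oc12 | target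

## Step count and risks

Total steps: 10. Longest linear sequence: 9 (steps 1, 2, 3, 5, 6, 7, 8, 9, 10); step 4 is the side branch.

Most likely to fail, step 7: the aldehyde is electron-rich and flanked by two ortho oxygens, so Breslow intermediate formation may be slow. The acidic C–H between the ketone, the aryl group and the aryloxy group can also add to the aldehyde (Rap–Stoermer-type aldol) instead. Fallback: set out from 11 and use a one-electron umpolung of the same aldehyde carbon. SmI2 (2.5 equiv) with t-BuOH in THF at −78 °C effects ketyl–ketone pinacol cyclisation to 2-[2,4-bis(methoxymethoxy)phenyl]-5-(methoxymethoxy)-3-(3-methylbut-2-en-1-yl)-7-[(3-methylbut-2-en-1-yl)oxy]-3,4-dihydro-2H-chromene-3,4-diol F1. 2-Iodoxybenzoic acid in DMSO at rt then oxidises only the secondary benzylic alcohol without glycol cleavage, and the route is rejoined at 12.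

Second, step 5: the Mitsunobu coupling joins a hindered, chelated phenol to a secondary benzylic carbinol on an electron-rich ring, so ionisation, C-alkylation or acyloin tautomerisation may compete. Fallback: set out from 7 and make the electrophile separately. MsCl and Et3N in CH2Cl2 at −20 °C give 1-[2,4-bis(methoxymethoxy)phenyl]-5-methyl-2-oxohex-4-en-1-yl methanesulfonate F2, used crude. The caesium phenoxide of 9 (Cs2CO3, DMF, 0 °C, short reaction time to limit aldol side reaction) displaces it by SN2 at the carbonyl-activated carbon, and the route is rejoined at 10.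

Third, step 9: the free ortho 1,1-dimethylallyl phenol can go on at 190 °C to the abnormal Claisen product or to a cyclised coumaran, and some C6 isomer may form. Fallback: set out from 15 and run the rearrangement with acylative interception of the phenol as it forms. Ac2O and NaOAc in N,N-diethylaniline at 190 °C give 2-[2,4-bis(methoxymethoxy)phenyl]-5-(methoxymethoxy)-8-(2-methylbut-3-en-2-yl)-3-(3-methylbut-2-en-1-yl)-4-oxo-4H-chromen-7-yl acetate F3, which cannot undergo the phenol-dependent side reactions and is easier to separate from any C6 isomer. K2CO3 in MeOH at 0 °C then removes the acetate, and the route is rejoined at 16.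

## Further compounds

F1 | step 7 | 2-[2,4-bis(methoxymethoxy)phenyl]-5-(methoxymethoxy)-3-(3-methylbut-2-en-1-yl)-7-[(3-methylbut-2-en-1-yl)oxy]-3,4-dihydro-2H-chromene-3,4-diol, racemic diastereomer mixture | OC1c2c(OCOC)cc(OCC=C(C)C)cc2OC(c2ccc(OCOC)cc2OCOC)C1(O)CC=C(C)C
F2 | step 5 | 1-[2,4-bis(methoxymethoxy)phenyl]-5-methyl-2-oxohex-4-en-1-yl methanesulfonate, racemic | CC(C)=CCC(=O)C(OS(C)(=O)=O)c1ccc(OCOC)cc1OCOC
F3 | step 9 | 2-[2,4-bis(methoxymethoxy)phenyl]-5-(methoxymethoxy)-8-(2-methylbut-3-en-2-yl)-3-(3-methylbut-2-en-1-yl)-4-oxo-4H-chromen-7-yl acetate | CC(=O)Oc1cc(OCOC)c2c(=O)c(CC=C(C)C)c(-c3ccc(OCOC)cc3OCOC)oc2c1C(C)(C)C=C
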